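The data come from a simulation on assumed constants; noise was put on by code.

| setting | violet | blue | west | east |
|---|---|---|---|---|
| substrate | 20 mM | 20 mM | 20 mM | 20 mM |
| partner | 2.5 equiv | 2.5 equiv | 2.50 equiv | 2.50 equiv |
| initiator | 3.5 mol% | 5.5 mol% | 2.5 mol% | 2.5 mol% |
| radical scavenger | 0.05 mol% | 0.05 mol% | 0.05 mol% | 0.05 mol% |
| remark | run made earlier | run made earlier |  |  |
| time |  |  | 15 min | 20 min |

- violet (time / min: substrate / %, product / %, first chain carrier / %): 0.667: 97.6, 2.6, 0.3; 1.33: 94.9, 5.7, 0.3; 2.50: 90.7, 9.6, 0.4; 5.00: 81.9, 17.4, 0; 10.0: 70.6, 30.7, 0
- blue (time / min: substrate / %, product / %, first chain carrier / %): 0.667: 97.0, 3.4, 0; 1.33: 94.0, 6.5, 0.2; 2.50: 88.1, 12.2, 0.6; 5.00: 77.6, 23.5, 0.4; 10.0: 62.7, 37.2, 0.1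

(scatter of a reading: 0.5 percentage points)

* which of these there is most of at the end, counted by the substrate in it, west (product / substrate / first chain carrier)
* which of these there is most of at the end, counted by the substrate in it, east (product / substrate / first chain carrier)
* how much there is at the end of the one of these that leads, in percent of the substrate charged: west
* how much there is at the end of the one of these that leads, in percent of the substrate charged: east



The easy step comes first: I take the natural logarithm of the fall in c(substrate) over the first 5.00 min, and call that loss one block. It is 0.200 in violet and 0.254 in blue. Their ratio of 1.27 stands near 1.25, the square root of the ratio of initiator loadings, so I scale by that root. The two runs then give a first block of 0.170 for west and east, a pseudo-first-order way of counting.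

The second block is smaller: 0.744 of the first in violet and 0.841 in blue. I take their mean, 0.792, as a shrink factor and assume that it holds for each later block. The gap between the two readings is the weak point of my reckoning.

Blocks that shrink by a fixed factor add up to a limit, so the rate's decline implies an end. I carry the rest level 44.2%, the percentage of substrate left once the shrinking blocks have summed to their limit. Summing the blocks gives me 66.3% substrate in west at 15 min and 60.9% in east at 20 min. Each is more than the percentage that has left the substrate, so I expect substrate to lead in both.

The forecast names substrate for west and substrate for east, with 65% (61.5% to 68%) and 58% (53% to 62.5%). Its ground is “the rate goes as the square root of initiator”. My figures are higher than its central values but lie inside its ranges.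

The flasks give substrate at 66.2% in west and substrate at 60.3% in east.

    2 second chain carrier → ended chains A (k = 1.50 × 10⁹ L mol⁻¹ s⁻¹)
    substrate + initiating radical → capped initiator + first chain carrier (k = 4.83 × 10⁶ L mol⁻¹ s⁻¹)
    2 first chain carrier → ended chains B (k = 1.00 × 10⁹ L mol⁻¹ s⁻¹)
    second chain carrier + radical scavenger → ended chains C (k = 6.61 × 10⁷ L mol⁻¹ s⁻¹)
    partner + first chain carrier → product + second chain carrier (k = 48900 L mol⁻¹ s⁻¹)
    initiator → 2 initiating radical (k = 0.00122 s⁻¹)
    substrate + second chain carrier → by-product + first chain carrier (k = 27300 L mol⁻¹ s⁻¹)

Neither flask has come to rest at its asked time: west still has 33% of its initiator and east 23%, and their substrate, 66.2% in west and 60.3% in east, stands above my rest level of 44.2%. Left until 150 min, west holds 38.4% substrate, 61.4% product and 0% initiator. East, left until 200 min, holds 38.3% substrate, and my rest level stands 5.8 percentage points above the west figure and 5.9 points above the east figure. The longer wait still takes 28 points of substrate from west and 22 points from east.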